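A flat curve beside a gap in the balance tempts one to call the catalyst dead, so I asked first what the end state had to be.

| setting | Monday's | Friday's | Sunday's | flask |
|---|---|---|---|---|
| substrate | 0.32 M | 0.48 M | 0.64 M | 0.64 M |
| precatalyst | 10 mol% | 10 mol% | 15 mol% | 10 mol% |
| remark | run made earlier | run made earlier | run made earlier |  |
| time |  |  |  | 12 d |

| run | time / d | substrate / % | over-reaction product / % | target / % |
|---|---|---|---|---|
| Monday's | 2.08 | 0 | 44.9 | 0 |
| Monday's | 4.00 | 0.2 | 45.2 | 1.1 |
| Monday's | 6.00 | 1.3 | 43.2 | 0.5 |
| Monday's | 8.00 | 0.3 | 44.0 | 0 |
| Monday's | 10.0 | 0.2 | 44.9 | 1.0 |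
| Monday's | 12.0 | 1.0 | 47.1 | 1.1 |
| Monday's | 15.0 | 0 | 46.3 | 0 |
| Friday's | 1.25 | 0 | 48.0 | 2.5 |
| Friday's | 1.67 | 0 | 51.4 | 0.6 |
| Friday's | 2.50 | 0 | 49.2 | 0 |
| Friday's | 4.00 | 0.1 | 50.3 | 0 |
| Friday's | 6.00 | 0 | 52.4 | 0 |
| Friday's | 10.0 | 0 | 51.8 | 0 |
| Friday's | 15.0 | 0 | 51.4 | 0 |
| Sunday's | 3.00 | 0 | 60.4 | 0.4 |
| Sunday's | 6.00 | 0 | 59.2 | 0 |
| Sunday's | 8.00 | 1.0 | 62.2 | 0 |
| Sunday's | 12.0 | 0.8 | 61.2 | 1.7 |
| Sunday's | 15.0 | 0 | 59.8 | 0 |

(each reading ± 1 percentage point)

- the numbers in the tables scatter with a standard deviation of 1 percentage point
- in a conversion other conformer counts as not yet reacted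
- the reaction counts as stopped when no species that holds the substrate changes by six tenths of a point or more over the second half of the time

- the state of affairs at 12 d: stopped, and by what, or still going (other conformer counts as not reacted) (no working catalyst is left / forward and back rates have come level / all of the substrate has reacted / it is still moving)
- part of the substrate that has turned into other species by 12 d (other conformer does not count)
- over-reaction product at 12 d, in percent of the substrate charged

I read the runs as a ladder. On the first rung stood substrate: Friday's run read 0% at 1.25 d, earlier than the asked 12 d. Next came target, 2.5% at that reading and 0% at 2.50 d. Last came the plateau of over-reaction product, so I placed the flask at 12 d on its plateau, and the question was its height.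

At 10 mol% the plateau means were 45.1% on Monday's run and 50.6% on Friday's. A fixed number of turnovers per catalyst gives one height at one loading, but these differ by 5.5 percentage points with a scatter of 1 point. So I took the plateau as a race between two routes, with the gap an unread second product and the substrate used up, as Sunday's 0% at 6.00 d suggested.

I measured the race by the split ratio r, over-reaction product over the rest (a selectivity factor), against c, substrate times loading. Sunday's plateau mean was 60.6%, so from Monday's to Sunday's run r went from 0.821 to 1.54, while c went from 0.0320 M to 0.0960 M. That gave n = 0.570 for the split exponent n, the power of c that I assumed r to follow. Scaling from Sunday's run, I reckoned r = 1.22 for the flask, so 54.9%, and a stop for want of substrate.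

The forecast gave no working catalyst is left, conversion 56% and 55.5%, holding that “the catalyst dies”. We nearly agreed on the height but parted on the gap.

The flask gave all of the substrate has reacted, conversion 100% and 55.1%.

    substrate ⇌ other conformer (K = 7.10, k = 0.0680 /h)
    substrate + catalyst → catalyst + target (k = 6.70 /M/h)
    catalyst + other conformer → catalyst + isomer of the product (k = 18.0 /M/h)
    2 catalyst ⇌ resting dimer (K = 7.40 /M, k = 530 /M/h)
    precatalyst → catalyst (k = 0.0560 /h)
    target → over-reaction product (k = 0.200 /h)

The gap in the flask at 12 d was isomer of the product, 44.9%, with other conformer at 0%. At 0.297 d in the flask substrate went to target 1.7 times as fast as it went to other conformer (the forward step alone), while the end split in the flask, over-reaction product over isomer of the product, came to 1.23, against the r = 1.22 I had reckoned with n = 0.570.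

For the neighbour with 2.5 mol% of precatalyst, scaling again from Sunday's run, n gave r = 0.553, so 35.6% over-reaction product. The computed neighbour held 34.4%, with more isomer of the product, 65.6%.

All runs are calculated for an exercise, noise included.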